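**Plan**

Numbering: seven-membered ring C1 (CH–acetonyl), C2 (C=O), C3 (C–OH), C12, C11, C10 (C–CH3), C13 (CH–enol ester arm); cyclohexane C7–C8–C9–C10–C11–C12; pyran C3–C4–O5–C6(CH3)2–C7–C12; arms C13–C14=C15–O and C1–C16–C17(=O)–C18.
Retrosynthesis: first the C15–O acyl bond, then C1–C2 and C1–C13. C1 lies between the C2 ketone and C13, so removing it with its arm leaves C2 bonded to C13, a bicyclo[3.3.1]nonan-3-one made of two six-membered rings (C7–C12 and C12–C3–C2–C13–C10–C11). Then C13–C14, C3–OH, C4–O5 and C3–C4 (pyran), and last C12–C3 and C10–C13 (a three-carbon bridge on the carvone ring).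
Forward: carvone cyclohexane, second carbocycle by α,α′-annulation, removal of the C11 carbonyl, pyran by oxa-Michael closure, six-to-seven ring enlargement with the diazoalkane, enol ester last.
Stereochemistry: C7 from (R)-carvone; C10 by axial enolate alkylation cis to the C7 side chain; C12 by the bridging ring closure; C3 and C13 by reagent approach to the exo face of the bicycle; C1 by equilibration next to C2; the E enol ester by O-acylation of the aldehyde.

Key step: step 12

Remark: C1 is epimerisable; the epimer of the target, with the C1 arm trans to the C13 arm, is assumed to be the more stable one.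

**Route**

Step 1
Reactants: 1 (R)-carvone
Product: 3 (5R)-5-(2-hydroxypropan-2-yl)-2-methylcyclohex-2-en-1-one, via organomercurial 2 (not isolated)
Conditions: Hg(OAc)2, THF/H2O, rt; then NaBH4, aq NaOH, 0 °C
Reagents that add atoms: water, O
Why: Markovnikov hydration by oxymercuration–demercuration, in which Hg(OAc)2 adds only to the electron-rich 1,1-disubstituted alkene and not to the enone, water opens the mercurinium ion at the tertiary carbon and NaBH4 replaces mercury by hydrogen, leaving the C7 stereocentre of carvone untouched.

Step 2
Reactants: 3 (5R)-5-(2-hydroxypropan-2-yl)-2-methylcyclohex-2-en-1-one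
Product: 5 (2R,5R)-2-[2-(chloromethyl)prop-2-en-1-yl]-5-(2-hydroxypropan-2-yl)-2-methylcyclohexan-1-one, via lithium enolate 4 (not isolated)
Conditions: Li, NH3/THF, −78 °C; then 3-chloro-2-(chloromethyl)prop-1-ene (excess), −78 to −33 °C
Reagents that add atoms: 3-chloro-2-(chloromethyl)prop-1-ene, C=C(CCl)CCl
Why: Dissolving-metal reduction of the enone gives the C10=C11 lithium enolate regiospecifically (reductive alkylation), and the allylic chloride alkylates C10 by axial attack on the half-chair that keeps the C7 side chain equatorial, which is expected to place the new arm cis to that side chain (the minor C10 epimer is removed by chromatography).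

Step 3
Reactants: 5 (2R,5R)-2-[2-(chloromethyl)prop-2-en-1-yl]-5-(2-hydroxypropan-2-yl)-2-methylcyclohexan-1-one
Product: 6 6-(2-hydroxypropan-2-yl)-1-methyl-3-methylidenebicyclo[3.3.1]nonan-9-one (side chain on the face of the cyclohexane that carries the new bridge)
Conditions: KOtBu, THF, 0 °C to rt
Reagents that add atoms: none
Why: Intramolecular enolate alkylation completing an α,α′-annulation of the cyclohexanone, in which C12 is the only enolisable position and the 6-(enolendo)-exo-tet closure can only occur on the face that carries the C10 arm, which fixes C12 and closes the bicyclo[3.3.1]nonane.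

Step 4
Reactants: 6 6-(2-hydroxypropan-2-yl)-1-methyl-3-methylidenebicyclo[3.3.1]nonan-9-one
Product: 8 2-(1-methyl-3-methylidenebicyclo[3.3.1]nonan-6-yl)propan-2-ol, via hydrazone 7 (not isolated)
Conditions: N2H4·H2O, KOH, diethylene glycol, 130 °C; then 200 °C
Reagents that add atoms: none
Why: Wolff–Kishner reduction removes the bridging C11 carbonyl once it has activated C10 and C12; the ketone sits between two bridgeheads and cannot epimerise, and the isolated alkene and the tertiary alcohol tolerate the hot base.

Step 5
Reactants: 8 2-(1-methyl-3-methylidenebicyclo[3.3.1]nonan-6-yl)propan-2-ol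
Product: 10 6-(2-hydroxypropan-2-yl)-1-methylbicyclo[3.3.1]nonan-3-one, via ozonide 9 (not isolated)
Conditions: O3, CH2Cl2, −78 °C; then PPh3, −78 °C to rt
Reagents that add atoms: ozone, [O-][O+]=O
Why: Ozonolysis of the only alkene with reductive work-up unveils the C2 ketone in the middle of the three-carbon bridge without touching a stereocentre.

Step 6
Reactants: 10 6-(2-hydroxypropan-2-yl)-1-methylbicyclo[3.3.1]nonan-3-one
Product: 14 6-(2-hydroxypropan-2-yl)-1-methyl-4-methylidenebicyclo[3.3.1]nonan-3-one, via lithium enolate 11 (not isolated), via Mannich base 12 (not isolated), via ammonium iodide 13 (not isolated)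
Conditions: LiN(iPr)2 (2.2 equiv), THF, −78 °C; dimethylmethyleneammonium iodide, −78 to 0 °C; then MeI, CH2Cl2, rt; then aq NaHCO3, rt
Reagents that add atoms: dimethylmethyleneammonium iodide, C=[N+](C)C.[I-]
Why: Kinetic deprotonation by the hindered amide is expected at C3, the methylene beside the CH bridgehead C12, and not at C13, which is neopentylic beside the quaternary C10 (the preference known for 3,3-disubstituted cyclohexanones), and Mannich reaction of this enolate followed by N-methylation and elimination of trimethylamine (Mannich methylenation) gives the C3=C4 enone, in which C3 is no stereocentre.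

Step 7
Reactants: 14 6-(2-hydroxypropan-2-yl)-1-methyl-4-methylidenebicyclo[3.3.1]nonan-3-one
Product: 16 tricyclic hydroxy ketone (C2 ketone; C3 hydroxyl anti to C7; pyran C3–C4–O5–C6–C7–C12 closed), via potassium enolate 15 (not isolated)
Conditions: KN(SiMe3)2, THF, −78 to −40 °C; then 3-phenyl-2-(phenylsulfonyl)oxaziridine, −78 °C
Reagents that add atoms: 3-phenyl-2-(phenylsulfonyl)oxaziridine, O=S(=O)(N1OC1c1ccccc1)c1ccccc1
Why: The C6 potassium alkoxide adds to C4 in an intramolecular oxa-Michael reaction (6-endo-trig) that closes the pyran and gives the C2=C3 enolate regiospecifically, and electrophilic hydroxylation of this enolate by the N-sulfonyloxaziridine occurs on the exo face of C3, opposite to C7 and the new pyran ring, so that the C3 hydroxyl ends up anti to C7 as in the target.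

Step 8
Reactants: 16 tricyclic hydroxy ketone
Product: 17 trimethylsilyl ether of the tricyclic hydroxy ketone
Conditions: 1-(trimethylsilyl)imidazole, CH2Cl2, rt
Reagents that add atoms: 1-(trimethylsilyl)imidazole, C[Si](C)(C)n1ccnc1
Why: Silylation of the tertiary alcohol with a neutral silyl donor masks the α-ketol against rearrangement and O-alkylation without enolising the ketone.

Step 9
Reactants: 17 trimethylsilyl ether of the tricyclic hydroxy ketone
Product: 19 C13-allyl ketone (allyl on the exo face and cis to the C3 silyloxy group), via lithium enolate 18 (not isolated)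
Conditions: LiN(iPr)2, THF, −78 °C; then allyl bromide, −78 to −30 °C
Reagents that add atoms: allyl bromide, C=CCBr
Why: Enolate alkylation in which the ketone, with C3 quaternary, can only enolise towards C13, and allyl bromide is expected to approach on the exo face, anti to the vicinal C10–C9 bond and away from the C7–C8–C9 bridge (axial attack), placing the allyl group, the latent C14–C15 aldehyde, cis to the C3 silyloxy group.

Step 10
Reactants: 20 3-methylbut-3-en-1-ol; 21 4-methylbenzenesulfonohydrazide
Product: 23 N'-(3-methylbut-3-en-1-ylidene)-4-methylbenzenesulfonohydrazide, via 3-methylbut-3-enal 22 (not isolated)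
Conditions: Dess–Martin periodinane, pyridine, CH2Cl2, 0 °C; filtered; then 21, MeOH, 0 °C
Reagents that add atoms: none
Why: Dess–Martin oxidation under pyridine buffering gives the β,γ-unsaturated aldehyde without conjugation of the double bond, and condensation with the sulfonyl hydrazide in the same operation captures it as the stable hydrazone.

Step 11
Reactants: 23 N'-(3-methylbut-3-en-1-ylidene)-4-methylbenzenesulfonohydrazide
Product: 25 4-diazo-2-methylbut-1-ene (cold toluene solution, used at once), via sodium salt 24 (not isolated)
Conditions: NaOMe, MeOH, rt; evaporated; then 90–110 °C, 0.1 mbar, distilled into toluene at −78 °C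
Reagents that add atoms: none
Why: Bamford–Stevens reaction in which the sodium salt loses sulfinate on heating and the volatile diazoalkane is removed under vacuum as it forms and collected cold, where its intramolecular dipolar cycloaddition is slow.

Step 12
Reactants: 19 C13-allyl ketone; 25 4-diazo-2-methylbut-1-ene
Product: 28 ring-expanded ketone (2-methylallyl at C1 trans to the allyl at C13), via diazonium alkoxide 26 (not isolated), via C1 epimer 27 (not isolated)
Conditions: Sc(OTf)3 (10 mol %), 25 (3 equiv), toluene, −78 to −40 °C; then DBU, toluene, rt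
Reagents that add atoms: none
Why: Sc(OTf)3 binds the C2 carbonyl oxygen, the diazo carbon of 25 adds to C2 to give the diazonium alkoxide 26, and the C2–C13 bond antiperiplanar to the C1–N bond shifts to C1 as dinitrogen leaves, so that C1–C2 and C1–C13 are formed. This is the Lewis acid catalysed homologation of a cyclic ketone with a non-stabilised diazoalkane, a known diazoalkane–carbonyl ring expansion of the Tiffeneau–Demjanov type. The seven-membered ring is not closed directly but arises by enlargement of the six-membered ring C12–C3–C2–C13–C10–C11 through the 1,2-shift. C13 migrates with retention and keeps the configuration set in step 9, whereas C1 is formed without control and is then equilibrated by DBU through the C2 enolate to the isomer with the 2-methylallyl group trans to the C13 allyl group. The step needs migration of C13 rather than C3, and this is secured because C3 is quaternary, carries the electron-withdrawing silyloxy group and pushes the 2-methylallyl substituent of 26 away from itself, which puts the leaving group anti to C2–C13. A second insertion is not expected because the product ketone is branched on both sides, and the diazoalkane is used cold and in excess because it cyclises on itself at room temperature.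

Step 13
Reactants: 28 ring-expanded ketone
Product: 30 keto aldehyde (C15 aldehyde; C17 methyl ketone; C3 trimethylsilyl ether), via bis-ozonide 29 (not isolated)
Conditions: O3, CH2Cl2, −78 °C; then PPh3, −78 °C to rt
Reagents that add atoms: ozone, [O-][O+]=O
Why: Ozonolysis with reductive work-up cleaves both terminal alkenes in one operation, the 2-methylallyl group to the C17 methyl ketone and the allyl group to the C15 aldehyde, each with loss of its CH2 terminus and without touching a stereocentre.

Step 14
Reactants: 30 keto aldehyde
Product: 31 (E)-enol 3-methylbut-2-enoate bearing the C3 trimethylsilyl ether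
Conditions: 3-methylbut-2-enoic anhydride, Et3N, DMAP, THF, 40 °C
Reagents that add atoms: 3-methylbut-2-enoic anhydride, CC(C)=CC(=O)OC(=O)C=C(C)C
Why: Enol ester formation by O-acylation of the aldehyde enolate, which the amine generates far more readily than any ketone enolate, with the acylpyridinium formed from the anhydride and DMAP; the E isomer is expected to predominate because the acyloxy group avoids the branched C13, and any Z isomer would be removed by chromatography.

Step 15
Reactants: 31 (E)-enol 3-methylbut-2-enoate bearing the C3 trimethylsilyl ether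
Product: 32 CNP0237201.2
Conditions: HF·pyridine, pyridine, THF, 0 °C
Reagents that add atoms: none
Why: Fluoride-induced cleavage of the tertiary trimethylsilyl ether under pyridine buffering frees the C3 hydroxyl without hydrolysing the enol ester or disturbing the α-ketol.

**Compound list**

1 | (R)-carvone, (5R)-2-methyl-5-(prop-1-en-2-yl)cyclohex-2-en-1-one | CC1=CC[C@H](CC1=O)C(C)=C | starting material
2 | (5R)-5-[1-(acetoxymercurio)-2-hydroxypropan-2-yl]-2-methylcyclohex-2-en-1-one (carbinol carbon as a mixture; not isolated) | CC1=CC[C@H](CC1=O)C(C)(O)C[Hg]OC(C)=O | intermediate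
3 | (5R)-5-(2-hydroxypropan-2-yl)-2-methylcyclohex-2-en-1-one | CC1=CC[C@H](CC1=O)C(C)(C)O | intermediate
4 | dilithium C10=C11 enolate alkoxide from 3 (not isolated) | [Li]OC1=C(C)CC[C@H](C1)C(C)(C)O[Li] | intermediate
5 | (2R,5R)-2-[2-(chloromethyl)prop-2-en-1-yl]-5-(2-hydroxypropan-2-yl)-2-methylcyclohexan-1-one | OC(C)(C)[C@@H]1CC[C@](C)(CC(=C)CCl)C(=O)C1 | intermediate
6 | 6-(2-hydroxypropan-2-yl)-1-methyl-3-methylidenebicyclo[3.3.1]nonan-9-one, side chain cis to the methylidene bridge | OC(C)(C)[C@@H]1CC[C@]2(C)CC(=C)C[C@H]1C2=O | intermediate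
7 | hydrazone of 6 (not isolated) | OC(C)(C)[C@@H]1CC[C@]2(C)CC(=C)C[C@H]1C2=NN | intermediate
8 | 2-(1-methyl-3-methylidenebicyclo[3.3.1]nonan-6-yl)propan-2-ol | OC(C)(C)[C@@H]1CC[C@]2(C)CC(=C)C[C@H]1C2 | intermediate
9 | spiro-1,2,4-trioxolane (ozonide) of 8 (not isolated) | OC(C)(C)[C@@H]1CC[C@]2(C)CC3(OCOO3)C[C@H]1C2 | intermediate
10 | 6-(2-hydroxypropan-2-yl)-1-methylbicyclo[3.3.1]nonan-3-one | OC(C)(C)[C@@H]1CC[C@]2(C)CC(=O)C[C@H]1C2 | intermediate
11 | dilithium C2=C3 enolate alkoxide of 10 (not isolated) | [Li]OC(C)(C)[C@@H]1CC[C@]2(C)CC(O[Li])=C[C@H]1C2 | intermediate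
12 | C3-(dimethylaminomethyl) ketone, Mannich base (C3 unassigned; not isolated) | OC(C)(C)[C@@H]1CC[C@]2(C)CC(=O)C(CN(C)C)[C@H]1C2 | intermediate
13 | trimethylammonium iodide of 12 (not isolated) | OC(C)(C)[C@@H]1CC[C@]2(C)CC(=O)C(C[N+](C)(C)C)[C@H]1C2.[I-] | intermediate
14 | 6-(2-hydroxypropan-2-yl)-1-methyl-4-methylidenebicyclo[3.3.1]nonan-3-one | OC(C)(C)[C@@H]1CC[C@]2(C)CC(=O)C(=C)[C@H]1C2 | intermediate
15 | potassium C2=C3 enolate of the pyran-fused ketone (not isolated) | [K]OC1=C2COC(C)(C)[C@@H]3CC[C@@](C)(C[C@@H]32)C1 | intermediate
16 | tricyclic hydroxy ketone: pyran-fused bicyclo[3.3.1]nonan-3-one, C3–OH anti to C7 | O=C1[C@]2(O)COC(C)(C)[C@@H]3CC[C@@](C)(C[C@@H]32)C1 | intermediate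
17 | trimethylsilyl ether of 16 | O=C1[C@]2(O[Si](C)(C)C)COC(C)(C)[C@@H]3CC[C@@](C)(C[C@@H]32)C1 | intermediate
18 | lithium C2=C13 enolate of 17 (not isolated) | [Li]OC=1[C@]2(O[Si](C)(C)C)COC(C)(C)[C@@H]3CC[C@@](C)(C[C@@H]32)C=1 | intermediate
19 | C13-allyl ketone, key-step precursor (allyl exo, cis to C3–OSiMe3) | O=C1[C@]2(O[Si](C)(C)C)COC(C)(C)[C@@H]3CC[C@@](C)(C[C@@H]32)[C@H]1CC=C | intermediate
20 | 3-methylbut-3-en-1-ol | CC(=C)CCO | starting material
21 | 4-methylbenzenesulfonohydrazide | Cc1ccc(cc1)S(=O)(=O)NN | starting material
22 | 3-methylbut-3-enal (not isolated) | CC(=C)CC=O | intermediate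
23 | N'-(3-methylbut-3-en-1-ylidene)-4-methylbenzenesulfonohydrazide | CC(=C)C/C=N/NS(=O)(=O)c1ccc(C)cc1 | intermediate
24 | sodium salt of 23 (not isolated) | CC(=C)C/C=N/[N-]S(=O)(=O)c1ccc(C)cc1.[Na+] | intermediate
25 | 4-diazo-2-methylbut-1-ene | C=C(C)CC=[N+]=[N-] | intermediate
26 | scandium-bound diazonium alkoxide, drawn as the metal-free zwitterion (C1 and C2 unassigned; not isolated) | C=C(C)CC([N+]#N)C1([O-])[C@]2(O[Si](C)(C)C)COC(C)(C)[C@@H]3CC[C@@](C)(C[C@@H]32)[C@H]1CC=C | intermediate
27 | C1 epimer of 28 (not isolated) | C=C(C)C[C@H]1C(=O)[C@]2(O[Si](C)(C)C)COC(C)(C)[C@@H]3CC[C@@](C)(C[C@@H]32)[C@H]1CC=C | intermediate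
28 | ring-expanded ketone, 2-methylallyl at C1 trans to allyl at C13 | C=C(C)C[C@@H]1C(=O)[C@]2(O[Si](C)(C)C)COC(C)(C)[C@@H]3CC[C@@](C)(C[C@@H]32)[C@H]1CC=C | intermediate
29 | bis-ozonide of 28 (ozonide carbons unassigned; not isolated) | CC1(OCOO1)C[C@@H]2C(=O)[C@]3(O[Si](C)(C)C)COC(C)(C)[C@@H]4CC[C@@](C)(C[C@@H]43)[C@H]2CC5OCOO5 | intermediate
30 | keto aldehyde with C3 trimethylsilyl ether | CC(=O)C[C@@H]1C(=O)[C@]2(O[Si](C)(C)C)COC(C)(C)[C@@H]3CC[C@@](C)(C[C@@H]32)[C@H]1CC=O | intermediate
31 | (E)-enol 3-methylbut-2-enoate with C3 trimethylsilyl ether | CC(=O)C[C@@H]1C(=O)[C@]2(O[Si](C)(C)C)COC(C)(C)[C@@H]3CC[C@@](C)(C[C@@H]32)[C@H]1/C=C/OC(=O)C=C(C)C | intermediate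
32 | CNP0237201.2 | CC(=O)C[C@@H]1C(=O)[C@]2(O)COC(C)(C)[C@@H]3CC[C@@](C)(C[C@@H]32)[C@H]1/C=C/OC(=O)C=C(C)C | target

**Step count**

Total: 15 steps. Longest linear sequence: 13 steps from (R)-carvone (steps 1–9 and 12–15); the diazoalkane is a 2-step branch (steps 10–11).

**Steps most likely to fail**

Step 12, ring expansion. The secondary diazo carbon may add too slowly to the C2 carbonyl, which is branched on both sides. The diazoalkane may be lost meanwhile through its own intramolecular cycloaddition, or C3 may migrate instead of C13. The fallback sets out from 19 and separates homologation from introduction of the arm. (Trimethylsilyl)diazomethane with AlMe3 in CH2Cl2 at −78 to 0 °C, a known homologation with a smaller and storable reagent, should give the α-trimethylsilyl cycloheptanone F1. Dilute acid on work-up protodesilylates it to the cycloheptanone unsubstituted at C1 F2. Because C3 is quaternary, F2 has one enolisable position only, so LiN(iPr)2 followed by 3-bromo-2-methylprop-1-ene alkylates C1. Equilibration with DBU then returns to the route at 28.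

Step 9, allylation at C13. Facial selectivity may be poor because the electrophile must approach the enolate on the face that already carries the C3 silyloxy group; attack from the other face would give the C13 epimer, which cannot be corrected once C13 is no longer next to the ketone. The fallback sets out from 14 and allylates before any oxygen sits on C3. Catalytic KOtBu in THF effects the oxa-Michael closure alone and gives the pyran-fused ketone with hydrogen at C3 F3. Kinetic deprotonation with LiN(iPr)2 at the C13 methylene and allyl bromide give the C13-allyl ketone F4 by attack on an unencumbered exo face. KN(SiMe3)2 then removes the axial C3 hydrogen (the remaining C13 hydrogen is equatorial and shielded), and the N-sulfonyloxaziridine gives the C13-allyl hydroxy ketone F5. Silylation with 1-(trimethylsilyl)imidazole returns to the route at 19.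

Step 14, enol ester formation. O-acylation of the aldehyde enolate may give an E/Z mixture, and the enolate may instead undergo intramolecular aldol addition to the C17 ketone. The fallback sets out from 30 and avoids the enolate. 3-Methylbut-2-enoyl chloride with catalytic ZnCl2 in CH2Cl2 adds across the aldehyde (known addition of acyl chlorides to aldehydes) to give the 1-chloroalkyl ester F6. Dehydrochlorination with 2,4,6-collidine proceeds by anti elimination from the conformer that keeps C13 and the acyloxy group apart, which should favour the E alkene, and returns to the route at 31.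

Further compounds
F1 | step 12 | α-trimethylsilyl cycloheptanone (SiMe3 on C1, C1 unassigned) | C[Si](C)(C)C1C(=O)[C@]2(O[Si](C)(C)C)COC(C)(C)[C@@H]3CC[C@@](C)(C[C@@H]32)[C@H]1CC=C
F2 | step 12 | cycloheptanone unsubstituted at C1 | C1C(=O)[C@]2(O[Si](C)(C)C)COC(C)(C)[C@@H]3CC[C@@](C)(C[C@@H]32)[C@H]1CC=C
F3 | step 9 | pyran-fused ketone with hydrogen at C3 | O=C1[C@@H]2COC(C)(C)[C@@H]3CC[C@@](C)(C[C@@H]32)C1
F4 | step 9 | C13-allyl ketone with hydrogen at C3 | O=C1[C@@H]2COC(C)(C)[C@@H]3CC[C@@](C)(C[C@@H]32)[C@H]1CC=C
F5 | step 9 | C13-allyl hydroxy ketone | O=C1[C@]2(O)COC(C)(C)[C@@H]3CC[C@@](C)(C[C@@H]32)[C@H]1CC=C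
F6 | step 14 | 1-chloroalkyl 3-methylbut-2-enoate at C15 (C15 unassigned) | CC(=O)C[C@@H]1C(=O)[C@]2(O[Si](C)(C)C)COC(C)(C)[C@@H]3CC[C@@](C)(C[C@@H]32)[C@H]1CC(Cl)OC(=O)C=C(C)C
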